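**Plan**
- Retrosynthesis: the C7 methyl is traced back to a C7 ketone (enol triflate, methylzinc coupling). Ring A of that spiro ketone is then cut at C8–C9 and at C6–C11, leaving a ring-B methyl ketone (C6, C7, C8) and a C9–C10–C11 unit.
- Enabling feature: in ring A, C7 lies between C6 and C8, so a C7 carbonyl makes both its α-carbons nucleophilic. The C10 bromine lies between C9H2 and the gem-dimethyl carbon C11, so C9 can carry a triflate for SN2 and C11 a chloride that ionizes with bromine assistance. Together this is a [3+3] annulation.
- Forward: ring B comes intact from (R)-limonene and receives its trans C2–Cl/C3–Br pair before ring A exists. The isopropenyl group becomes the acetyl group, ring A is closed onto C6 in one flask, and the C7 carbonyl is replaced by the methyl group last.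
- Stereochemistry: C2 and C3 come from the limonene stereocentre via the trans epoxide, chloride opening at C2 with inversion and bromide return at C3 anti to chlorine. That centre (C6) then passes through an enol and is set again by ring-B face control in the annulation. C10 comes from catalytic enantioselective bromochlorination of prenol and is never broken.

Key step: step 7

Remark: chamigrene numbering is used (ring B = C1–C6 with C2–Cl and C3–Br/Me; ring A = C6–C11 with C7=C8, C10–Br and gem-dimethyl C11); the target is read as (2S,3S,6S,10R). The ligand antipode in step 5 is assumed to be the one that gives the R bromide.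

**Step 1**
Reactants: 1 (R)-limonene
Product: 3 trans-limonene oxide (1S,2R,4R)-1,2-epoxy-p-menth-8-ene, via bromohydrin 2 (not isolated)
Conditions: NBS, acetone/H2O, 0 °C; then NaOH (aq), 0 °C to rt
Reagents that add atoms: water (O)
Why: Halohydrin formation at the more electron-rich ring alkene is trans-diaxial (water at the tertiary carbon, bromine at C2 on the face opposite to the isopropenyl group), and intramolecular Williamson closure then puts the epoxide oxygen cis to the isopropenyl group.

**Step 2**
Reactants: 3 trans-limonene oxide
Product: 4 (1S,2S,4R)-2-chloro-1-methyl-4-(prop-1-en-2-yl)cyclohexan-1-ol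
Conditions: LiCl, AcOH, THF, rt
Reagents that add atoms: lithium chloride ([Li+].[Cl-])
Why: Trans-diaxial (Fürst–Plattner) epoxide opening of this isomer takes place at the secondary carbon C2 by SN2 with inversion, which fixes C2–Cl anti to the tertiary hydroxyl group.

**Step 3**
Reactants: 4 chlorohydrin
Product: 5 1-[(1R,3S,4S)-3-chloro-4-hydroxy-4-methylcyclohexyl]ethan-1-one
Conditions: O3, CH2Cl2/MeOH, −78 °C; then Me2S
Reagents that add atoms: ozone ([O-][O+]=O)
Why: Ozonolysis with reductive work-up cleaves the 1,1-disubstituted alkene to the methyl ketone that supplies C7 and C8; no stereocentre is touched.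

**Step 4**
Reactants: 5 hydroxy ketone
Product: 6 1-[(1R,3S,4S)-4-bromo-3-chloro-4-methylcyclohexyl]ethan-1-one
Conditions: Me3SiBr, CH2Cl2, 0 °C
Reagents that add atoms: bromotrimethylsilane (C[Si](C)(C)Br)
Why: SN1 exchange of the tertiary hydroxyl for bromide; bromide should enter axially, anti to the axial C2–Cl bond that shields (or bridges) the other face, so the trans-diaxial bromochloride results with retention at C3.

**Step 5**
Reactants: 7 prenol (3-methylbut-2-en-1-ol)
Product: 8 (2R)-2-bromo-3-chloro-3-methylbutan-1-ol
Conditions: NBS, ClTi(OiPr)3, chiral tridentate salicylaldimine (Schiff base) ligand (cat.), hexanes, −20 °C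
Reagents that add atoms: N-bromosuccinimide (O=C1CCC(=O)N1Br); chlorotitanium triisopropoxide (CC(C)O[Ti](Cl)(OC(C)C)OC(C)C)
Why: Titanium-mediated catalytic enantioselective bromochlorination of an allylic alcohol; bromine goes to C2 and chloride opens the bromonium ion at the tertiary carbon (Markovnikov), the ligand-bound titanium alkoxide selecting the alkene face.

**Step 6**
Reactants: 8 bromochloro alcohol
Product: 9 (2R)-2-bromo-3-chloro-3-methylbutyl trifluoromethanesulfonate
Conditions: Tf2O, 2,6-lutidine, CH2Cl2, −78 °C
Reagents that add atoms: triflic anhydride (O=S(=O)(OS(=O)(=O)C(F)(F)F)C(F)(F)F)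
Why: Sulfonylation of the primary alcohol with a hindered base at low temperature; the stereocentre is not involved and the triflate is used at once.

**Step 7**
Reactants: 6 bromochloro methyl ketone; 9 bromochloro triflate
Product: 12 (4R,6R,8S,9S)-4,9-dibromo-8-chloro-5,5,9-trimethylspiro[5.5]undecan-1-one, via lithium enolate 10 (not isolated), via alkylated ketone 11 (not isolated)
Conditions: LiN(SiMe3)2, THF, −78 °C; then 9, −78 to −30 °C; volatiles removed under vacuum; HFIP, 25 to 40 °C
Reagents that add atoms: none
Why: Proposed new method: the kinetic lithium enolate 10 (carbanion at C8) displaces the primary triflate of 9 by SN2 (C8–C9), and in HFIP the tertiary C11–Cl bond of 11 then ionizes with anchimeric help from the C10 bromine to a bromonium ion that is opened at C11, anti to bromine, by C6 of the more substituted enol of the C7 ketone (C6–C11) with loss of HCl. The closest known reaction types are the α,α′-annulation of a ketone with a 1,3-dielectrophile, the bromonium cyclization set off by solvolysis of a vicinal bromochloride in HFIP (known with alkene terminators) and the Lewis-acid-mediated α-tert-alkylation of silyl enol ethers with tertiary chlorides. Ring A is the only ring closed, in the 6-endo mode at the bromonium ion (C10 and C11 both end in the ring) through a chair with the C10 bromine equatorial; C8 cannot compete since it would close a four-membered ring, and capture by the carbonyl oxygen gives a tert-alkyl oxocarbenium ion that should reopen under the same ionizing conditions and drain to the C–C bonded ketone. C10 is not a reacting centre and keeps the R configuration of 9 because bromine bridges and returns on its own face. The new spiro centre C6 is set by the face of the ring-B enol that C11 attacks: equatorial entry on the ring-B chair that holds the C2 chlorine equatorial puts C11 cis to chlorine, attack on the other face would press the C7 oxygen against an axial C2 chlorine, and the two enol geometries interconvert through the ketone so that the matched chair is always available. The step needs C-alkylation of the enolate ahead of elimination at the β-bromo triflate, which the low temperature and the lithium counter-ion in THF should secure, and ionization at C11 ahead of the ring-B tertiary bromide, which the far better neighbouring-group help of bromine (at C11) than of chlorine (at C3) should secure.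

**Step 8**
Reactants: 12 spiro ketone
Product: 14 (4R,6R,8S,9S)-4,9-dibromo-8-chloro-5,5,9-trimethylspiro[5.5]undec-1-en-1-yl trifluoromethanesulfonate, via potassium enolate 13 (not isolated)
Conditions: KN(SiMe3)2, THF, −78 °C; then PhNTf2
Reagents that add atoms: N-phenylbis(trifluoromethanesulfonimide) (O=S(=O)(N(c1ccccc1)S(=O)(=O)C(F)(F)F)C(F)(F)F)
Why: Enol triflate formation; C6 is quaternary, so the ketone can enolize only toward C8 and a single regioisomer forms, while the equatorial C10 bromine has neither an antiperiplanar hydrogen nor the alignment for 1,3-closure onto the enolate.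

**Step 9**
Reactants: 14 enol triflate
Product: 15 (4R,6S,8S,9S)-4,9-dibromo-8-chloro-1,5,5,9-tetramethylspiro[5.5]undec-1-ene, the target [(2S,3S,6S,10R) in chamigrene numbering]
Conditions: MeZnCl, Pd(PPh3)4 (cat.), THF, rt
Reagents that add atoms: methylzinc chloride (C[Zn]Cl)
Why: Negishi coupling puts the methyl group on C7 and leaves the double bond at C7=C8; unactivated secondary and tertiary alkyl halides should not add to zerovalent palladium carrying triphenylphosphine under these mild conditions.

**Compound list**
1 | (R)-limonene | CC(=C)[C@@H]1CCC(C)=CC1 | starting material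
2 | (1S,2S,4R)-2-bromo-1-methyl-4-(prop-1-en-2-yl)cyclohexan-1-ol (bromohydrin) | CC(=C)[C@@H]1CC[C@](C)(O)[C@@H](Br)C1 | intermediate
3 | trans-limonene oxide, (1S,2R,4R)-1,2-epoxy-p-menth-8-ene | CC(=C)[C@@H]1CC[C@]2(C)O[C@@H]2C1 | intermediate
4 | (1S,2S,4R)-2-chloro-1-methyl-4-(prop-1-en-2-yl)cyclohexan-1-ol | CC(=C)[C@@H]1CC[C@](C)(O)[C@@H](Cl)C1 | intermediate
5 | 1-[(1R,3S,4S)-3-chloro-4-hydroxy-4-methylcyclohexyl]ethan-1-one | CC(=O)[C@@H]1CC[C@](C)(O)[C@@H](Cl)C1 | intermediate
6 | 1-[(1R,3S,4S)-4-bromo-3-chloro-4-methylcyclohexyl]ethan-1-one | CC(=O)[C@@H]1CC[C@](C)(Br)[C@@H](Cl)C1 | intermediate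
7 | prenol (3-methylbut-2-en-1-ol) | CC(C)=CCO | starting material
8 | (2R)-2-bromo-3-chloro-3-methylbutan-1-ol | OC[C@@H](Br)C(C)(C)Cl | intermediate
9 | (2R)-2-bromo-3-chloro-3-methylbutyl trifluoromethanesulfonate | O=S(=O)(OC[C@@H](Br)C(C)(C)Cl)C(F)(F)F | intermediate
10 | lithium 1-[(1R,3S,4S)-4-bromo-3-chloro-4-methylcyclohexyl]ethen-1-olate (lithium enolate) | [Li+].[O-]C(=C)[C@@H]1CC[C@](C)(Br)[C@@H](Cl)C1 | intermediate
11 | (4R)-4-bromo-1-[(1R,3S,4S)-4-bromo-3-chloro-4-methylcyclohexyl]-5-chloro-5-methylhexan-1-one (alkylated ketone) | ClC(C)(C)[C@H](Br)CCC(=O)[C@@H]1CC[C@](C)(Br)[C@@H](Cl)C1 | intermediate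
12 | (4R,6R,8S,9S)-4,9-dibromo-8-chloro-5,5,9-trimethylspiro[5.5]undecan-1-one | O=C1CC[C@@H](Br)C(C)(C)[C@]12CC[C@](C)(Br)[C@@H](Cl)C2 | intermediate
13 | potassium (4R,6R,8S,9S)-4,9-dibromo-8-chloro-5,5,9-trimethylspiro[5.5]undec-1-en-1-olate (potassium enolate) | [K+].[O-]C1=CC[C@@H](Br)C(C)(C)[C@]12CC[C@](C)(Br)[C@@H](Cl)C2 | intermediate
14 | (4R,6R,8S,9S)-4,9-dibromo-8-chloro-5,5,9-trimethylspiro[5.5]undec-1-en-1-yl trifluoromethanesulfonate | O=S(=O)(OC1=CC[C@@H](Br)C(C)(C)[C@]12CC[C@](C)(Br)[C@@H](Cl)C2)C(F)(F)F | intermediate
15 | (4R,6S,8S,9S)-4,9-dibromo-8-chloro-1,5,5,9-tetramethylspiro[5.5]undec-1-ene | CC1=CC[C@@H](Br)C(C)(C)[C@]12CC[C@](C)(Br)[C@@H](Cl)C2 | target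

**Step count:** 9 steps in total. The longest linear sequence is 7 steps (steps 1, 2, 3, 4, 7, 8, 9); steps 5 and 6 form the second branch.

**Steps most likely to fail**

Most at risk is step 7 (Proposed new method). What may go wrong:
- In the first stage the enolate may remove a proton from the β-bromo triflate or react through oxygen.
- In the ionizing stage the carbonyl oxygen or the solvent may hold the bromonium ion.
- The ring-B tertiary bromide may ionize as well.
- C11 may add to the wrong face of ring B.

The fallback makes the same two bonds in the opposite order with known reactions. Ketone 6 would be converted into its more substituted silyl enol ether {1-[(3S,4S)-4-bromo-3-chloro-4-methylcyclohexylidene]ethoxy}trimethylsilane F1 (Me3SiOTf, Et3N, CH2Cl2; the terminal isomer would be hydrolysed back to 6). Alcohol 8 would be converted into (2R)-2-bromo-3-chloro-3-methylbutyl 4-methylbenzenesulfonate F2 (TsCl, pyridine). TiCl4 in CH2Cl2 at −78 °C should join them by α-tert-alkylation of the silyl enol ether with the tertiary chloride (C6–C11), giving the keto tosylate (2S)-3-[(1R,3S,4S)-1-acetyl-4-bromo-3-chloro-4-methylcyclohexyl]-2-bromo-3-methylbutyl 4-methylbenzenesulfonate F3. C6 epimers would be separated at this stage. KN(SiMe3)2 in THF would then close ring A by intramolecular alkylation of the methyl ketone enolate at C9 (C8–C9), returning to the route at spiro ketone 12.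

Second is step 4. The cation at C3 may lose a proton to give an allylic chloride, or bromide may return on both faces. The fallback avoids the cation. Hydroxy ketone 5 would be dehydrated with POCl3 in pyridine; this is an anti elimination, and the axial C2 chlorine leaves no antiperiplanar hydrogen on C2, so the double bond should form away from C2, giving 1-[(1R,5S)-5-chloro-4-methylcyclohex-3-en-1-yl]ethan-1-one F4. A cobalt-hydride hydrogen-atom-transfer Markovnikov hydrobromination (Co(acac)2, PhSiH3, TsBr) would then form the tertiary C3 radical, which should take up bromine anti to the neighbouring chlorine, returning to the route at ketone 6.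

Third is step 8. The base may act on the halides before the enolate is triflated, by loss of HBr from ring B through a methyl hydrogen or by closure of the C8 enolate onto C10. The fallback uses no enolate and also replaces step 9. Spiro ketone 12 would be methylenated with Cp2TiMe2 in toluene at 65 °C to (4R,6S,8S,9S)-4,9-dibromo-8-chloro-5,5,9-trimethyl-1-methylidenespiro[5.5]undecane F5. A catalytic amount of p-TsOH in CH2Cl2 should then move the exocyclic double bond into the ring to the more substituted C7=C8 position, returning to the route at target 15.

**Further compounds**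
F1 | step 7 | {1-[(3S,4S)-4-bromo-3-chloro-4-methylcyclohexylidene]ethoxy}trimethylsilane | CC(O[Si](C)(C)C)=C1CC[C@](C)(Br)[C@@H](Cl)C1
F2 | step 7 | (2R)-2-bromo-3-chloro-3-methylbutyl 4-methylbenzenesulfonate | Cc1ccc(cc1)S(=O)(=O)OC[C@@H](Br)C(C)(C)Cl
F3 | step 7 | (2S)-3-[(1R,3S,4S)-1-acetyl-4-bromo-3-chloro-4-methylcyclohexyl]-2-bromo-3-methylbutyl 4-methylbenzenesulfonate | CC(=O)[C@]1(C(C)(C)[C@H](Br)COS(=O)(=O)c2ccc(C)cc2)CC[C@](C)(Br)[C@@H](Cl)C1
F4 | step 4 | 1-[(1R,5S)-5-chloro-4-methylcyclohex-3-en-1-yl]ethan-1-one | CC(=O)[C@@H]1CC=C(C)[C@@H](Cl)C1
F5 | step 8 | (4R,6S,8S,9S)-4,9-dibromo-8-chloro-5,5,9-trimethyl-1-methylidenespiro[5.5]undecane | C=C1CC[C@@H](Br)C(C)(C)[C@]12CC[C@](C)(Br)[C@@H](Cl)C2
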